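**Structural features**

The target is a p-terphenyl. Its central benzene ring (ring B) is hexasubstituted: two 4-hydroxyphenyl rings (rings A and C) sit para to each other at C1' and C4', and four acyloxy groups sit at C2', C3', C5' and C6'. Ring B is therefore the tetra-ester of a tetrahydroxybenzene, the reduced form of a 2,5-diaryl-3,6-dihydroxybenzoquinone. The four acyl groups are identical (2Z)-3-[(2S,3S)-3-methyloxiran-2-yl]prop-2-enoyl chains: C1 is the ester carbonyl, C2=C3 is a Z alkene, C4–C5 is a trans epoxide and C6 is a methyl group. Each chain holds two adjacent stereocentres (C4 and C5, both S), eight in all; the chains are remote from one another, so the configuration has to be set by a reagent at four independent sites. The fragile groups are the Z-enoates (isomerised by reversible conjugate addition or when a free Z-acid is activated), the vinyl epoxides (opened by acid, soft nucleophiles and zerovalent palladium), the aryl esters on an electron-poor ring (easily hydrolysed) and the unacylated tetrol core (oxidised by air to the quinone). The core is easy; the real difficulty is placing four Z-configured, enantiopure epoxy-enoates on a crowded, base-sensitive ring without E/Z leakage. The route exploits atoms C2–C5 of each chain: without the epoxide oxygen they form a (2Z,4E)-diene, and joining C2 to C5 turns that diene into a cis-4-methylcyclobut-2-ene-1-carboxylate (ring C1 = chain C2, ring C4 = chain C5), an acyl unit with no alkene geometry to lose.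

**Logic of the disconnections**

19 to 18: the two phenolic O–H bonds of rings A and C are traced back to O–Si bonds. The outer phenols must be told apart from the four core oxygens during acylation, and a silyl ether can be removed at the end without hydrogenation, strong acid or base. Nothing is gained in skeleton, only in regiocontrol. The forward step must cleave two aryl silyl ethers while sparing four aryl esters, four Z-enoates and four vinyl epoxides.

18 to 17: the eight epoxide C–O bonds (two per chain, at C4 and C5) are removed. This erases all eight stereocentres in one transform and leaves an achiral tetraene. The forward step must be a reagent-controlled epoxidation of a trans alkene that picks the distal, more electron-rich C4=C5 bond over the enoate C2=C3 bond, four times, at a pH the aryl esters survive.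

17 to 16: in the retrosynthetic sense C2 and C5 of each chain are joined by a σ bond, giving four cis-disubstituted cyclobutenes. The cut is made here because the Z geometry then does not yet exist at the stage where an acyl group has to be activated and attached. Four labile alkene geometries are replaced by four robust rings. The forward step must open each ring with the ester rotating inward and the methyl outward, without reagents that could isomerise the product.

16 to 14 and 13: the four ester C–O bonds are cut. This divides the molecule into the core and two copies of a symmetric acyl donor, each of which hands over both of its acyl groups. The forward step must acylate four flanked phenolic OH groups exhaustively, under exclusion of air, without epimerising the acyl unit at its α-carbon and without heating.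

13 to 11 (through 12): one acyl–oxygen bond of the anhydride is cut, which gives two copies of one small acid. Activation is thereby finished, and its urea removed, before the air-sensitive 14 is generated, so 14 meets a ready acyl donor. The forward step must dehydrate without base, nucleophilic catalyst or heat, so that the ring stays closed and cis.

14 to 8: the four core O–H bonds are traced back to O–benzyl bonds. 14 cannot be stored, and benzyl ethers fall under neutral hydrogenolysis that leaves aryl silyl ethers alone and is run before any alkene is present. The forward step must deliver 14 under a reducing atmosphere for immediate use.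

8 to 5 and 2 (through 6 and 7): the two aryl–aryl bonds at C1' and C4' are cut. Ring B is then a symmetric dibromide with all four oxygens already in place, so the terphenyl arises by a two-directional coupling with a single aryl nucleophile. The forward step must couple twice at bromides that are each flanked by two ortho alkoxy groups.

5 to 3 (through 4), and 2 to 1: four O–benzyl bonds and the hydroquinone-to-quinone redox relation lead to a catalogue quinone; one O–Si bond leads to a catalogue phenol. The only demand is that 4 is alkylated before air reaches it.

11 to 9 (through 10): the C–H bond at the methyl-bearing ring carbon is traced back to a C–O bond of a bicyclic lactone, and the ring σ bond opposite the alkene to a photochemical closure of a pyranone. The cis fusion of 10 fixes the face of the carboxylate. The forward step must deliver hydride to the methyl-bearing allyl terminus, on the face anti to the carboxylate, so that methyl and CO2H end cis.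

**Other disconnections considered**

All three alternatives rebuild ring B instead of buying it. None addresses the side chains, so each would replace only steps 1, 2, 3 and 6 and would still need steps 4, 5 and 7–10.

Alternative 1: The cut is through ring bonds C1'–C2' and C3'–C4'. Ring B comes from the cyclopentadienone A2 (3,4-bis(benzyloxy)-2,5-bis[4-(triisopropylsilyloxy)phenyl]cyclopenta-2,4-dien-1-one) as the four-carbon unit and vinylene carbonate A3 as the two-carbon unit. In the forward key step A2 and A3 undergo a thermal Diels–Alder addition, and the bridged ketone adduct then loses its one-carbon carbonyl bridge by cheletropic extrusion to give the cyclohexadiene A1.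
- In its favour: it needs no metal, both aryl groups are in place before the ring forms, and the two pairs of core oxygens arrive differentiated (carbonate versus benzyl).
- Against it here: A1 still has to be dehydrogenated to the arene, and its carbonate (base, which threatens the aryl silyl ethers) and benzyl groups removed before it reaches 14. A2 has to be made in several steps, and as an alkoxy-rich diene it is electronically mismatched with A3, so forcing temperatures and dimerisation of A2 are to be expected.
- Structure: it solves the core, not the Z-enoate/epoxide problem.
- Mechanism: it is a thermal, reagent-free pericyclic step, equal in kind and cleanliness to the chosen key step.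
- Step economy: it is worse, since 14 is reached here in four steps from catalogue compounds.
- Where it is better: the differentiated oxygen pairs would allow congeners with two different acyl groups. The target has four identical ones, so that advantage is not used.

Alternative 2: The cut is through ring bonds C2'–C3', C4'–C5' and C6'–C1'. Ring B comes from the silylene-tethered bis(ynol ether) A5 (diisopropylbis{[4-(triisopropylsilyloxy)phenyl]ethynyloxy}silane) and di-tert-butoxyethyne A6. In the forward key step a cationic monovalent rhodium catalyst, [Rh(cod)2]BF4 with a bisphosphine, effects a [2+2+2] cyclotrimerisation, the tether enforcing the union of the two oxygenated alkyne carbons, to give the benzodioxasilole A4.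
- In its favour: all six substituents of ring B are placed in one step with complete regiocontrol, no coupling at a hindered position is needed, and the oxygen pairs are again differentiated.
- Against it here: A5 and A6 are electron-rich ynol ethers that hydrolyse readily and are open to ketene-type side reactions and homo-oligomerisation. Making A5 requires O-selective double silylation of an aryl ynolate. Unmasking A4 needs strong acid for the tert-butyl ethers and fluoride for the silylene, and the fluoride would also strip the outer silyl ethers.
- Structure: it is the equal of the chosen plan for the core pattern and better in convergence of ring construction.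
- Mechanism: a metal-templated cycloaddition of three sensitive partners is less predictable than a coupling on a preformed ring followed by a unimolecular pericyclic opening.
- Step economy: it is not shorter once A5 and A6 are counted.

Alternative 3: The cut is through ring bonds C3'–C4' and C6'–C1'. Ring B comes from two arylpyruvate units held as the bis(arylidene)dioxanedione A8 ((3Z,6Z)-3,6-bis[4-(benzyloxy)benzylidene]-1,4-dioxane-2,5-dione). In the forward key step NaOMe opens A8 and the two released arylpyruvate enolates C-acylate each other in a double Claisen-type condensation to give the dihydroxyquinone A7.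
- In its favour: it is biomimetic, uses the cheapest raw materials and needs no transition metal.
- Where it is equal or better: on paper the route to the atromentin skeleton is as short as the one chosen here, and cheaper.
- Against it here: A7 carries benzyl ethers on rings A and C, which cannot be removed at the end in the presence of dienoate or epoxy-enoate chains, and NaOMe would not tolerate aryl silyl ethers in their place, so a protecting-group exchange would have to be inserted. A7 is at the quinone level and must be reduced before acylation. Several condensation pathways compete in the dimerisation, so its efficiency is expected to be moderate.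
- Structure: it is the equal of the chosen plan for the carbon skeleton but worse in protecting-group fit.
- Mechanism: an ionic cascade in strong base, against a neutral coupling.
- Step economy: the extra exchange and reduction cancel its head start.

Key step: step 8

Remark: acid 11 is used as the racemate, so 13 is a mixture of racemic and meso anhydrides and 16 is a mixture of diastereomers in which every ring is cis; the lists show one of each, and all converge on the achiral 17.
Remark: in step 7 one molecule of 14 takes up two molecules of 13, because the carbodiimide returns the liberated 11 to 13 in the flask; a third equivalent of each is used as excess.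
Remark: quinone 3 (the dibromination product of 2,5-dihydroxy-1,4-benzoquinone) and the L-series Shi ketone (otherwise made from L-sorbose) are taken as catalogue compounds.
Remark: all eight epoxide carbons of 19 are S, which is the mirror image of the sense delivered by the D-fructose-derived ketone, so the L-series ketone is the correct one.

**Steps**

Step 1
Reactants: 1 4-bromophenol
Product: 2 (4-bromophenoxy)triisopropylsilane
Conditions: triisopropylsilyl chloride, imidazole, DMF, rt
Reagents that add atoms: triisopropylsilyl chloride, CC(C)[Si](Cl)(C(C)C)C(C)C
Why: Standard O-silylation of a phenol; the bulky triisopropylsilyl ether is chosen because it should survive aryllithium formation, cross-coupling, hydrogenolysis and the mildly basic epoxidation.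

Step 2
Reactants: 3 2,5-dibromo-3,6-dihydroxy-1,4-benzoquinone (bromanilic acid)
Product: 5 1,2,4,5-tetrakis(benzyloxy)-3,6-dibromobenzene, via 3,6-dibromobenzene-1,2,4,5-tetrol 4 (not isolated)
Conditions: Na2S2O4, K2CO3, BnBr, Bu4NI (cat.), DMF–H2O, Ar, rt → 60 °C
Reagents that add atoms: benzyl bromide, BrCc1ccccc1
Why: Dithionite reduces the quinone to the tetrahydroxyarene, and its phenoxides are O-benzylated in the same pot (reductive alkylation, Williamson ether synthesis) while excess reductant prevents re-oxidation. The ring is fully substituted, so C-alkylation cannot compete.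

Step 3
Reactants: 2 (4-bromophenoxy)triisopropylsilane; 5 1,2,4,5-tetrakis(benzyloxy)-3,6-dibromobenzene
Product: 8 2',3',5',6'-tetrakis(benzyloxy)-4,4''-bis(triisopropylsilyloxy)-1,1':4',1''-terphenyl, via [4-(triisopropylsilyloxy)phenyl]lithium 6 (not isolated), via [4-(triisopropylsilyloxy)phenyl]zinc chloride 7 (not isolated)
Conditions: 2 (2.5 equiv), n-BuLi, THF, −78 °C; ZnCl2, −78 °C → rt; then 5, Pd(OAc)2 (cat.), SPhos (cat.), THF, 60 °C
Reagents that add atoms: none
Why: Bromine–lithium exchange, transmetallation to zinc and a two-directional Negishi coupling. A dialkylbiarylphosphine ligand is suited to aryl bromides flanked by two ortho alkoxy groups, and the two C–Br bonds are equivalent, so the symmetric terphenyl should result.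

Step 4
Reactants: 9 6-methyl-2H-pyran-2-one
Product: 11 rac-(1R,4S)-4-methylcyclobut-2-ene-1-carboxylic acid (cis), via 1-methyl-2-oxabicyclo[2.2.0]hex-5-en-3-one 10 (not isolated)
Conditions: hν (300 nm), Et2O, 0 °C, flow; then Pd(OAc)2 (cat.), PBu3 (cat.), HCO2H, Et3N, THF, 0 °C → rt
Reagents that add atoms: none
Why: Irradiation effects the disrotatory photochemical 4π electrocyclisation of the pyranone to the cis-fused bicyclic β-lactone, which is kept in cold solution and never concentrated to dryness because strained lactones of this kind are thermally labile. Zerovalent palladium (formed in situ) ionises the allylic C–O bond with inversion, and hydride from the palladium formate is passed on the palladium face to the more substituted, methyl-bearing allyl terminus (palladium-catalysed formate hydrogenolysis of an allylic ester, Tsuji–Trost-type ionisation), so H enters anti to the carboxylate and methyl ends cis to CO2H. The work-up is kept at or below room temperature so that the ring does not open prematurely.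

Step 5
Reactants: 11 rac-(1R,4S)-4-methylcyclobut-2-ene-1-carboxylic acid
Product: 13 cis-4-methylcyclobut-2-ene-1-carboxylic anhydride (rac/meso mixture), via O-acylisourea 12 (not isolated)
Conditions: 11 (2.0 equiv), N,N'-dicyclohexylcarbodiimide (1.0 equiv), CH2Cl2, 0 °C; urea filtered off cold, concentrated below 20 °C
Reagents that add atoms: none
Why: Carbodiimide dehydration of a carboxylic acid: one molecule of 11 adds across the carbodiimide to give the O-acylisourea, and a second molecule attacks its acyl carbon to give the symmetric anhydride and the urea, which precipitates. No base, nucleophilic catalyst or heat is involved, so the cis relationship and the closed ring should be carried through unchanged.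

Step 6
Reactants: 8 2',3',5',6'-tetrakis(benzyloxy)-4,4''-bis(triisopropylsilyloxy)-1,1':4',1''-terphenyl
Product: 14 4,4''-bis(triisopropylsilyloxy)-[1,1':4',1''-terphenyl]-2',3',5',6'-tetrol
Conditions: H2 (1 atm), Pd/C, EtOAc–THF, rt; filtered under Ar, used at once
Reagents that add atoms: none
Why: Hydrogenolysis of aryl benzyl ethers is neutral, leaves aryl silyl ethers untouched and is run before any alkene is in the molecule. The tetrol forms under a reducing atmosphere and is handled air-free because it oxidises readily to the quinone.

Step 7
Reactants: 14 4,4''-bis(triisopropylsilyloxy)-[1,1':4',1''-terphenyl]-2',3',5',6'-tetrol; 13 cis-4-methylcyclobut-2-ene-1-carboxylic anhydride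
Product: 16 4,4''-bis(triisopropylsilyloxy)-[1,1':4',1''-terphenyl]-2',3',5',6'-tetrayl tetrakis(cis-4-methylcyclobut-2-ene-1-carboxylate) (mixture of cis diastereomers), via acylpyridinium carboxylate 15 (not isolated)
Conditions: 13 (3.0 equiv), N,N'-diisopropylcarbodiimide (3.0 equiv), 4-(dimethylamino)pyridine (0.4 equiv), CH2Cl2, −20 → 0 °C, Ar
Reagents that add atoms: none
Why: Acylation of the four phenolic OH groups by a symmetric anhydride under nucleophilic catalysis (Steglich-type conditions): 4-(dimethylamino)pyridine opens 13 to the N-acylpyridinium carboxylate, which acylates a phenol, and the carbodiimide dehydrates the liberated 11 back to 13, so both acyl groups of every anhydride are used and no stoichiometric amine base is present. The acyl donor has no alkene geometry that activation could scramble, and its α-proton is poorly acidic because removing it would place an allyl-type anion in a four-membered ring, so the cis relationship should survive and the low temperature keeps the rings closed.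

Step 8
Reactants: 16 4,4''-bis(triisopropylsilyloxy)-[1,1':4',1''-terphenyl]-2',3',5',6'-tetrayl tetrakis(cis-4-methylcyclobut-2-ene-1-carboxylate)
Product: 17 4,4''-bis(triisopropylsilyloxy)-[1,1':4',1''-terphenyl]-2',3',5',6'-tetrayl tetrakis[(2Z,4E)-hexa-2,4-dienoate]
Conditions: PhMe (degassed, 0.01 M), 2,6-di-tert-butyl-4-methylphenol (trace), 90–100 °C, Ar, dark
Reagents that add atoms: none
Why: Each cis-disubstituted cyclobutene undergoes a thermally allowed conrotatory 4π electrocyclic ring opening driven by release of ring strain: the ring C1–C4 σ bond becomes the two new π bonds (chain C2=C3 and C4=C5) and the former ring alkene becomes the C3–C4 single bond, so no σ bond is formed and no ring is closed; four rings are opened. Conrotation of a cis pair forces one substituent inward and the other outward, so every ring must give one Z and one E alkene. Torquoselectivity decides which: the methyl donor has a strong preference for outward rotation, whereas the ester has only a small intrinsic preference and its carbonyl π* orbital can interact with the breaking σ bond when it turns inward, so the ester rotates inward (2Z) and the methyl outward (4E). The closest known reaction type is the thermal opening of cis-4-substituted cyclobut-2-ene-1-carboxylic acid derivatives to (2Z,4E)-dienoic acid derivatives. No stereocentre is created; all eight sp3 centres of 16 are erased, which is why its diastereomeric composition does not matter. The selectivity required is torquoselectivity at four independent rings, secured by the cis relationship fixed in step 4 and carried through steps 5 and 7, and by the methyl-versus-ester competition inside each ring; the rings are insulated from one another, so the same preference should hold four times. The Z-enoate formed has no pathway for a 1,5-hydrogen shift (its C4=C5 alkene is E) and meets no acid, base or nucleophile, which is the reason for unveiling the diene only after the esters are in place. High dilution and a radical inhibitor are meant to suppress Diels–Alder or radical oligomerisation of the tetraene.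

Step 9
Reactants: 17 4,4''-bis(triisopropylsilyloxy)-[1,1':4',1''-terphenyl]-2',3',5',6'-tetrayl tetrakis[(2Z,4E)-hexa-2,4-dienoate]
Product: 18 4,4''-bis(triisopropylsilyloxy)-[1,1':4',1''-terphenyl]-2',3',5',6'-tetrayl tetrakis{(2Z)-3-[(2S,3S)-3-methyloxiran-2-yl]prop-2-enoate}
Conditions: 1,2:4,5-di-O-isopropylidene-β-L-erythro-2,3-hexodiulo-2,6-pyranose (ent-Shi ketone, 0.3 equiv per alkene), Oxone (2KHSO5·KHSO4·K2SO4), K2CO3, Bu4NHSO4, MeCN–CH2(OMe)2 / aq. Na2B4O7–Na2EDTA (pH ca. 9.5–10), −10 → 0 °C
Reagents that add atoms: potassium peroxymonosulfate (active salt of Oxone), [K+].[O-]S(=O)(=O)OO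
Why: Shi epoxidation: the chiral dioxirane formed from the ketone and KHSO5 transfers oxygen through a spiro transition state, and trans-disubstituted alkenes are its best substrates. The electrophilic oxidant should take the distal C4=C5 bond and leave the electron-poor enoate C2=C3 bond, as it does with other dienoates. The L-series ketone attacks the face that gives (4S,5S) at every chain, the mirror image of the (R,R) sense of the D-series ketone; the four alkenes react independently, so any mismatched event gives a diastereomer and not the enantiomer.

Step 10
Reactants: 18 4,4''-bis(triisopropylsilyloxy)-[1,1':4',1''-terphenyl]-2',3',5',6'-tetrayl tetrakis{(2Z)-3-[(2S,3S)-3-methyloxiran-2-yl]prop-2-enoate}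
Product: 19 4,4''-dihydroxy-[1,1':4',1''-terphenyl]-2',3',5',6'-tetrayl tetrakis{(2Z)-3-[(2S,3S)-3-methyloxiran-2-yl]prop-2-enoate} (CNP0249571.1)
Conditions: HF·pyridine, pyridine (excess), THF, 0 °C → rt; pH 7 phosphate buffer
Reagents that add atoms: none
Why: Fluoride cleaves the two aryl O–Si bonds, driven by the strength of the Si–F bond. Excess pyridine buffers the HF so that the vinyl epoxides and aryl esters should not be attacked, and no stereocentre or alkene is touched.

**Compound list**

1 | 4-bromophenol | Oc1ccc(Br)cc1 | starting material
2 | (4-bromophenoxy)triisopropylsilane | CC(C)[Si](Oc1ccc(Br)cc1)(C(C)C)C(C)C | intermediate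
3 | 2,5-dibromo-3,6-dihydroxy-1,4-benzoquinone (bromanilic acid) | O=C1C(Br)=C(O)C(=O)C(Br)=C1O | starting material
4 | 3,6-dibromobenzene-1,2,4,5-tetrol | Oc1c(O)c(Br)c(O)c(O)c1Br | intermediate (not isolated)
5 | 1,2,4,5-tetrakis(benzyloxy)-3,6-dibromobenzene | Brc1c(OCc2ccccc2)c(OCc2ccccc2)c(Br)c(OCc2ccccc2)c1OCc1ccccc1 | intermediate
6 | [4-(triisopropylsilyloxy)phenyl]lithium | [Li]c1ccc(O[Si](C(C)C)(C(C)C)C(C)C)cc1 | intermediate (not isolated)
7 | [4-(triisopropylsilyloxy)phenyl]zinc chloride | Cl[Zn]c1ccc(O[Si](C(C)C)(C(C)C)C(C)C)cc1 | intermediate (not isolated)
8 | 2',3',5',6'-tetrakis(benzyloxy)-4,4''-bis(triisopropylsilyloxy)-1,1':4',1''-terphenyl | c1ccccc1COc1c(OCc2ccccc2)c(-c2ccc(O[Si](C(C)C)(C(C)C)C(C)C)cc2)c(OCc2ccccc2)c(OCc2ccccc2)c1-c1ccc(O[Si](C(C)C)(C(C)C)C(C)C)cc1 | intermediate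
9 | 6-methyl-2H-pyran-2-one | CC1=CC=CC(=O)O1 | starting material
10 | (±)-1-methyl-2-oxabicyclo[2.2.0]hex-5-en-3-one (cis-fused; one enantiomer drawn) | C[C@]12C=C[C@H]1C(=O)O2 | intermediate (not isolated)
11 | rac-(1R,4S)-4-methylcyclobut-2-ene-1-carboxylic acid (cis; one enantiomer drawn) | C[C@H]1C=C[C@H]1C(=O)O | intermediate
12 | N,N'-dicyclohexyl-O-(cis-4-methylcyclobut-2-ene-1-carbonyl)isourea (one enantiomer drawn) | C[C@H]1C=C[C@H]1C(=O)OC(=NC1CCCCC1)NC1CCCCC1 | intermediate (not isolated)
13 | cis-4-methylcyclobut-2-ene-1-carboxylic anhydride (mixture of racemic and meso forms; one drawn) | C[C@H]1C=C[C@H]1C(=O)OC(=O)[C@@H]1C=C[C@@H]1C | intermediate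
14 | 4,4''-bis(triisopropylsilyloxy)-[1,1':4',1''-terphenyl]-2',3',5',6'-tetrol | Oc1c(O)c(-c2ccc(O[Si](C(C)C)(C(C)C)C(C)C)cc2)c(O)c(O)c1-c1ccc(O[Si](C(C)C)(C(C)C)C(C)C)cc1 | intermediate
15 | 1-(cis-4-methylcyclobut-2-ene-1-carbonyl)-4-(dimethylamino)pyridinium cis-4-methylcyclobut-2-ene-1-carboxylate (ion pair; one stereoisomer drawn) | C[C@H]1C=C[C@H]1C(=O)[n+]1ccc(N(C)C)cc1.C[C@H]1C=C[C@H]1C(=O)[O-] | intermediate (not isolated)
16 | 4,4''-bis(triisopropylsilyloxy)-[1,1':4',1''-terphenyl]-2',3',5',6'-tetrayl tetrakis(cis-4-methylcyclobut-2-ene-1-carboxylate) (mixture of cis diastereomers; one drawn) | C[C@H]1C=C[C@H]1C(=O)Oc1c(OC(=O)[C@@H]2C=C[C@@H]2C)c(-c2ccc(O[Si](C(C)C)(C(C)C)C(C)C)cc2)c(OC(=O)[C@@H]2C=C[C@@H]2C)c(OC(=O)[C@@H]2C=C[C@@H]2C)c1-c1ccc(O[Si](C(C)C)(C(C)C)C(C)C)cc1 | intermediate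
17 | 4,4''-bis(triisopropylsilyloxy)-[1,1':4',1''-terphenyl]-2',3',5',6'-tetrayl tetrakis[(2Z,4E)-hexa-2,4-dienoate] | C/C=C/C=C\C(=O)Oc1c(OC(=O)/C=C\C=C\C)c(-c2ccc(O[Si](C(C)C)(C(C)C)C(C)C)cc2)c(OC(=O)/C=C\C=C\C)c(OC(=O)/C=C\C=C\C)c1-c1ccc(O[Si](C(C)C)(C(C)C)C(C)C)cc1 | intermediate
18 | 4,4''-bis(triisopropylsilyloxy)-[1,1':4',1''-terphenyl]-2',3',5',6'-tetrayl tetrakis{(2Z)-3-[(2S,3S)-3-methyloxiran-2-yl]prop-2-enoate} | C[C@@H]1O[C@H]1/C=C\C(=O)Oc1c(OC(=O)/C=C\[C@@H]2O[C@H]2C)c(-c2ccc(O[Si](C(C)C)(C(C)C)C(C)C)cc2)c(OC(=O)/C=C\[C@@H]2O[C@H]2C)c(OC(=O)/C=C\[C@@H]2O[C@H]2C)c1-c1ccc(O[Si](C(C)C)(C(C)C)C(C)C)cc1 | intermediate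
19 | 4,4''-dihydroxy-[1,1':4',1''-terphenyl]-2',3',5',6'-tetrayl tetrakis{(2Z)-3-[(2S,3S)-3-methyloxiran-2-yl]prop-2-enoate} | C[C@@H]1O[C@H]1/C=C\C(=O)Oc1c(OC(=O)/C=C\[C@@H]2O[C@H]2C)c(-c2ccc(O)cc2)c(OC(=O)/C=C\[C@@H]2O[C@H]2C)c(OC(=O)/C=C\[C@@H]2O[C@H]2C)c1-c1ccc(O)cc1 | target

**Step count and least certain steps**

Total step count: 10. Longest linear sequence: 7 steps (1 → 2 → 8 → 14 → 16 → 17 → 18 → 19; the branch from 3 is equally long, the branch from 9 has 6 steps).

Step 8 (key step). The most likely failure is erosion of geometry summed over four sites: a small fraction of inward methyl rotation at each ring, or slow opening that calls for longer heating and lets the Z-enoates drift to E. Because the four rings open independently, a small leak per ring multiplies in the tetraene. The fallback builds the dienes by cross-coupling. It sets out from 14, which is esterified with commercial (Z)-3-iodoprop-2-enoic acid (carbodiimide, 0 °C) to give the terphenyl tetrakis[(2Z)-3-iodoprop-2-enoate] F1. A fourfold Stille coupling of F1 with (E)-tributyl(prop-1-en-1-yl)stannane (Pd2(dba)3, tri(2-furyl)phosphine, CuI, DMF, rt) proceeds with retention at both partners under neutral conditions and comes back to the route at 17.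

Step 4. Hydride may be delivered to the wrong allyl terminus (giving the 2-methylcyclobut-2-ene isomer), or palladium may exchange between the two faces of the cyclobutenyl fragment and so lose facial fidelity (giving the trans acid, whose ester would open to the E,E chain). The photoproduct may also decompose before it is reduced. The fallback avoids the cyclobutene altogether. It sets out from 9, which is treated with LiAlH4 in Et2O at low temperature. Conjugate hydride addition at C6 gives a 6H-pyran-2-olate that opens by a retro-oxa-6π process with the methyl group turning outward, the mode of attack expected for hydride and Grignard reagents on 2-pyranones; this gives (2Z,4E)-hexa-2,4-dienoic acid F2. F2 is converted with 1-chloro-N,N,2-trimethylprop-1-en-1-amine into (2Z,4E)-hexa-2,4-dienoyl chloride F3 under neutral conditions. F3 then acylates 14 in the presence of 2,6-lutidine and no nucleophilic catalyst, coming back to the route at 17 and bypassing 11, 13 and 16. The cost is that the Z geometry is exposed during activation.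

Step 7. Fourfold acylation of flanked OH groups may stop short, or 14 may oxidise to the quinone before all four positions are esterified, after which the remaining oxygens can no longer be acylated as phenols. The fallback makes the quinone the planned substrate and acylates reductively. It sets out from 14, which is deliberately oxidised with air in EtOAc to the stable, storable 3,6-dihydroxy-2,5-bis[4-(triisopropylsilyloxy)phenyl]-1,4-benzoquinone F4. F4 is then treated with zinc dust in the presence of 13 (5 equiv) and catalytic 4-(dimethylamino)pyridine in THF at 0 °C, so that each phenoxide is acylated as the reduction delivers it, and the sequence comes back to the route at 16.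

Step 9. The aryl esters may hydrolyse at the pH needed to generate the dioxirane, conversion may stop at partly epoxidised species, or facial selectivity at any one of the four alkenes may fall short and give diastereomers that are hard to remove. The fallback makes the epoxide before the chain meets the core. It sets out from 11, which is esterified with 2-(trimethylsilyl)ethanol to 2-(trimethylsilyl)ethyl cis-4-methylcyclobut-2-ene-1-carboxylate F5. Heating F5 gives 2-(trimethylsilyl)ethyl (2Z,4E)-hexa-2,4-dienoate F6. Shi epoxidation of this robust ester with the L-series ketone gives 2-(trimethylsilyl)ethyl (2Z)-3-[(2S,3S)-3-methyloxiran-2-yl]prop-2-enoate F7, which can be purified to a single stereoisomer. Bu4NF releases (2Z)-3-[(2S,3S)-3-methyloxiran-2-yl]prop-2-enoic acid F8, which is coupled with 14 (carbodiimide, catalytic 4-pyrrolidinopyridine, −20 °C), coming back to the route at 18. The cost is a delicate epoxy acid and a Z-acid that must be activated.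

Step 10. Cleavage of aryl triisopropylsilyl ethers by buffered HF is slow, and in that time the vinyl epoxides may be opened by acid (fluorohydrin formation or attack by a neighbouring carbonyl oxygen). The fallback reverses the order of the last two operations. It sets out from 17, whose silyl ethers are removed with Bu4NF–AcOH in THF at 0 °C, before any epoxide exists, to give the 4,4''-dihydroxyterphenyl tetrakis[(2Z,4E)-hexa-2,4-dienoate] F9. F9 is then epoxidised with the L-series ketone and Oxone at about pH 8 (NaHCO3, more ketone), where the phenols stay un-ionised and should be oxidised more slowly than the alkenes, coming back to the route at 19.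

**Further compounds**

F1 | step 8 | 4,4''-bis(triisopropylsilyloxy)-[1,1':4',1''-terphenyl]-2',3',5',6'-tetrayl tetrakis[(2Z)-3-iodoprop-2-enoate] | I/C=C\C(=O)Oc1c(OC(=O)/C=C\I)c(-c2ccc(O[Si](C(C)C)(C(C)C)C(C)C)cc2)c(OC(=O)/C=C\I)c(OC(=O)/C=C\I)c1-c1ccc(O[Si](C(C)C)(C(C)C)C(C)C)cc1
F2 | step 4 | (2Z,4E)-hexa-2,4-dienoic acid | C/C=C/C=C\C(=O)O
F3 | step 4 | (2Z,4E)-hexa-2,4-dienoyl chloride | C/C=C/C=C\C(Cl)=O
F4 | step 7 | 3,6-dihydroxy-2,5-bis[4-(triisopropylsilyloxy)phenyl]-1,4-benzoquinone | O=C1C(O)=C(c2ccc(O[Si](C(C)C)(C(C)C)C(C)C)cc2)C(=O)C(O)=C1c1ccc(O[Si](C(C)C)(C(C)C)C(C)C)cc1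
F5 | step 9 | 2-(trimethylsilyl)ethyl rac-(1R,4S)-4-methylcyclobut-2-ene-1-carboxylate | C[C@H]1C=C[C@H]1C(=O)OCC[Si](C)(C)C
F6 | step 9 | 2-(trimethylsilyl)ethyl (2Z,4E)-hexa-2,4-dienoate | C/C=C/C=C\C(=O)OCC[Si](C)(C)C
F7 | step 9 | 2-(trimethylsilyl)ethyl (2Z)-3-[(2S,3S)-3-methyloxiran-2-yl]prop-2-enoate | C[C@@H]1O[C@H]1/C=C\C(=O)OCC[Si](C)(C)C
F8 | step 9 | (2Z)-3-[(2S,3S)-3-methyloxiran-2-yl]prop-2-enoic acid | C[C@@H]1O[C@H]1/C=C\C(=O)O
F9 | step 10 | 4,4''-dihydroxy-[1,1':4',1''-terphenyl]-2',3',5',6'-tetrayl tetrakis[(2Z,4E)-hexa-2,4-dienoate] | C/C=C/C=C\C(=O)Oc1c(OC(=O)/C=C\C=C\C)c(-c2ccc(O)cc2)c(OC(=O)/C=C\C=C\C)c(OC(=O)/C=C\C=C\C)c1-c1ccc(O)cc1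
A1 | alternative 1 | cis-5,6-bis(benzyloxy)-4,7-bis[4-(triisopropylsilyloxy)phenyl]-3a,7a-dihydro-1,3-benzodioxol-2-one | O=C1O[C@H]2C(c3ccc(O[Si](C(C)C)(C(C)C)C(C)C)cc3)=C(OCc3ccccc3)C(OCc3ccccc3)=C(c3ccc(O[Si](C(C)C)(C(C)C)C(C)C)cc3)[C@H]2O1
A2 | alternative 1 | 3,4-bis(benzyloxy)-2,5-bis[4-(triisopropylsilyloxy)phenyl]cyclopenta-2,4-dien-1-one | O=C1C(c2ccc(O[Si](C(C)C)(C(C)C)C(C)C)cc2)=C(OCc2ccccc2)C(OCc2ccccc2)=C1c1ccc(O[Si](C(C)C)(C(C)C)C(C)C)cc1
A3 | alternative 1 | vinylene carbonate (1,3-dioxol-2-one) | O=C1OC=CO1
A4 | alternative 2 | 5,6-di-tert-butoxy-2,2-diisopropyl-4,7-bis[4-(triisopropylsilyloxy)phenyl]-1,3,2-benzodioxasilole | CC(C)[Si]1(C(C)C)Oc2c(-c3ccc(O[Si](C(C)C)(C(C)C)C(C)C)cc3)c(OC(C)(C)C)c(OC(C)(C)C)c(-c3ccc(O[Si](C(C)C)(C(C)C)C(C)C)cc3)c2O1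
A5 | alternative 2 | diisopropylbis{[4-(triisopropylsilyloxy)phenyl]ethynyloxy}silane | CC(C)[Si](C(C)C)(OC#Cc1ccc(O[Si](C(C)C)(C(C)C)C(C)C)cc1)OC#Cc1ccc(O[Si](C(C)C)(C(C)C)C(C)C)cc1
A6 | alternative 2 | di-tert-butoxyethyne | CC(C)(C)OC#COC(C)(C)C
A7 | alternative 3 | 2,5-bis(4-benzyloxyphenyl)-3,6-dihydroxy-1,4-benzoquinone | O=C1C(O)=C(c2ccc(OCc3ccccc3)cc2)C(=O)C(O)=C1c1ccc(OCc2ccccc2)cc1
A8 | alternative 3 | (3Z,6Z)-3,6-bis[4-(benzyloxy)benzylidene]-1,4-dioxane-2,5-dione | O=C1O/C(=C\c2ccc(OCc3ccccc3)cc2)C(=O)O/C1=C\c1ccc(OCc2ccccc2)cc1
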